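In the cyclohexane ring C5–C10 (elemane numbering), the adjacent carbinol carbons C8 and C9 each sit beside a ring carbon that bears a vinyl-type group (C7: C11=C13; C10: C1=C2). This is the signature of two carbonyl allylations. Cutting C7–C8 and C9–C10 therefore excises C8–C9 as glyoxal. The key step stitches glyoxal into an open thirteen-carbon chain that carries an E-allylboronate at C13 and a Z-allylboronate at C2, on either side of C5–C6. Two chair-like allylborations, inter- then intramolecular, close the carbocycle and relay C5/C6 to C7, C8, C9 and quaternary C10. Both isopropenyl groups are oxidised afterwards.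

Key step: step 10

Remark on numbering:
- C10 is the quaternary ring carbon (C14 methyl, C1=C2 vinyl).
- C9 is CH–OAc, and C8 is CH–O of the lactone.
- C7 bears C11(=C13H2)–C12(=O).
- C6 is CH–O-angelate.
- C5 bears C4(=C3H2)–C15HO.
- β is above and α below the ring when it is drawn with C10→C9→C8 clockwise.

Assumption: glyoxal is used as the anhydrous monomer, cracked from the commercial trimer dihydrate over P2O5 just before use.

Step 1
Reactants: 1 2,2-dimethoxyacetaldehyde; 2 ethyl 2-(triphenylphosphoranylidene)propanoate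
Product: 3 ethyl (E)-4,4-dimethoxy-2-methylbut-2-enoate
Conditions: CH2Cl2/H2O, 23 °C
Reagents that add atoms: none
Why: The Wittig olefination with a stabilised α-branched ylide is E-selective, which places C6 trans to the ester carbon (C13) and cis to the C12 methyl.

Step 2
Reactants: 3 ethyl (E)-4,4-dimethoxy-2-methylbut-2-enoate
Product: 4 ethyl (E)-2-methyl-4-oxobut-2-enoate
Conditions: Amberlyst-15, acetone/H2O, 23 °C
Reagents that add atoms: water, O
Why: Acid-catalysed acetal hydrolysis frees the enal without touching the ester or the alkene geometry.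

Step 3
Reactants: 4 ethyl (E)-2-methyl-4-oxobut-2-enoate; 5 2,4-dimethylpenta-1,3-diene
Product: 8 ethyl (2E,4R)-4-hydroxy-2,6-dimethyl-5-(prop-1-en-2-yl)hepta-2,6-dienoate, via 2,4-dimethylpentadienylpotassium 6 (not isolated), via pentadienyldiisopinocampheylborane 7 (not isolated)
Conditions: 5, n-BuLi/KOt-Bu, THF, −78 → −45 °C; (−)-Ipc2BOMe, then BF3·OEt2, −78 °C; 4, −78 °C; NaBO3·4H2O, THF/H2O, 23 °C
Reagents that add atoms: none
Why: In this Brown asymmetric allylboration the terminal pentadienylborane reacts at its γ-carbon through a chair, so C5 receives two identical isopropenyl groups and only C6 becomes stereogenic, the (+)-α-pinene-derived ligands directing attack to the Si face of 4 (6R).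

Step 4
Reactants: 8 ethyl (2E,4R)-4-hydroxy-2,6-dimethyl-5-(prop-1-en-2-yl)hepta-2,6-dienoate; 9 acryloyl chloride
Product: 10 ethyl (2E,4R)-4-(acryloyloxy)-2,6-dimethyl-5-(prop-1-en-2-yl)hepta-2,6-dienoate
Conditions: i-Pr2NEt, DMAP (cat.), CH2Cl2, 0 °C
Reagents that add atoms: none
Why: This is a standard O-acylation of a secondary alcohol, and no stereocentre is touched.

Step 5
Reactants: 10 ethyl (2E,4R)-4-(acryloyloxy)-2,6-dimethyl-5-(prop-1-en-2-yl)hepta-2,6-dienoate
Product: 11 ethyl (2E)-2-methyl-3-[(2R,3S)-4-methyl-6-oxo-3-(prop-1-en-2-yl)-3,6-dihydro-2H-pyran-2-yl]prop-2-enoate (trans lactone)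
Conditions: second-generation Grubbs catalyst RuCl2(=CHPh)(PCy3)(H2IMes) (5 mol %), toluene 0.005 M, 80 °C
Reagents that add atoms: none
Why: In this diastereotopic-group-selective ring-closing metathesis the ring enforces the Z relation of C5 and C2 across C10=C1, and trans closure (sets C5) should prevail because only it lets the residual isopropenyl and the C6 side chain stand antiperiplanar, free of 1,2-allylic strain with the C10 methyl; any cis isomer is removed by chromatography.

Step 6
Reactants: 11 trans lactone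
Product: 12 (2E,4R,5S,6Z)-2,6-dimethyl-5-(prop-1-en-2-yl)octa-2,6-diene-1,4,8-triol
Conditions: i-Bu2AlH (6 equiv), CH2Cl2, −78 → 0 °C
Reagents that add atoms: none
Why: Exhaustive 1,2-reduction of the enoate ester and of the unsaturated lactone gives both primary allylic alcohols with the E and Z geometries retained.

Step 7
Reactants: 12 (2E,4R,5S,6Z)-2,6-dimethyl-5-(prop-1-en-2-yl)octa-2,6-diene-1,4,8-triol
Product: 13 dimethyl [(2E,4R,5S,6Z)-4-hydroxy-2,6-dimethyl-5-(prop-1-en-2-yl)octa-2,6-diene-1,8-diyl] biscarbonate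
Conditions: ClCO2Me (2.1 equiv), pyridine, CH2Cl2, −30 → 0 °C
Reagents that add atoms: methyl chloroformate, COC(=O)Cl
Why: In this chemoselective carbonate formation the two primary allylic hydroxyls react much faster than the hindered secondary C6 hydroxyl.

Step 8
Reactants: 13 biscarbonate
Product: 14 (2E,4R,5S,6Z)-2,6-dimethyl-5-(prop-1-en-2-yl)-1,8-bis(4,4,5,5-tetramethyl-1,3,2-dioxaborolan-2-yl)octa-2,6-dien-4-ol
Conditions: B2pin2 (2.4 equiv), Pd2(dba)3 (2.5 mol %), DMSO, 40 °C
Reagents that add atoms: bis(pinacolato)diboron, CC1(C)OB(OC1(C)C)B1OC(C)(C)C(C)(C)O1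
Why: This Miyaura-type allylic borylation runs through π-allyl complexes formed from zerovalent palladium, delivers boron to the primary termini, keeps the E unit in its syn form, and keeps the Z unit because syn–anti exchange would need a tertiary σ-allyl palladium at C10.

Step 9
Reactants: 14 bis(allylboronate) alcohol; 15 angelic anhydride
Product: 16 (2E,4R,5S,6Z)-2,6-dimethyl-5-(prop-1-en-2-yl)-1,8-bis(4,4,5,5-tetramethyl-1,3,2-dioxaborolan-2-yl)octa-2,6-dien-4-yl (Z)-2-methylbut-2-enoate
Conditions: LiN(SiMe3)2, THF, −78 °C; 15, −78 → 0 °C; aq. NH4Cl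
Reagents that add atoms: none
Why: Acylation of the lithium alkoxide with the anhydride is a stereoconservative angeloylation, since no nucleophilic catalyst is present that could isomerise angelate to tiglate, and the product is used directly.

Step 10
Reactants: 16 bis(allylboronate) angelate; 17 glyoxal
Product: 19 6β-angeloyloxyelema-1,3,11(13)-triene-8α,9α-diol (5αH, 7αH, 10β-methyl), via boryloxy aldehyde 18 (not isolated)
Conditions: 17 (monomer, 2 equiv), 4 Å MS, toluene 0.02 M, −20 → 45 °C; aq. NaHCO3
Reagents that add atoms: none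
Why: Two consecutive carbonyl allylborations run through closed Zimmerman–Traxler chairs: the γ-monosubstituted, β-methyl-activated E-allylboronate (C13) adds first to one formyl group of 17 (bond C7–C8), and the α-boryloxy aldehyde 18 so released is captured intramolecularly by the slower, γ,γ-disubstituted Z-allylboronate (C2; bond C9–C10). The closest known reaction types are the tandem double allylboration of dialdehydes with bis(allyl)boron reagents and the intramolecular allylboration that gives 2-vinylcyclohexanols. The only ring closed is the carbocycle C5–C10, by 6-exo-trig attack of C10 on the C9 formyl group in a cis-decalin-like double chair. C7 is set by 1,3-allylic strain (C12 methyl against C6, H6 in the alkene plane) with attack anti to the bulky C5 branch, C8 by the E geometry (anti adduct, O8 trans to C11), C9 by the Z geometry (O9 cis to the new vinyl), and C10 by 1,3-allylic strain between C2 and C5 (H5 in the plane) together with equatorial C4, C11 and O8 in the forming chair. The step needs chemoselectivity between the two allylboronates and cyclisation in preference to 2:1 adducts: the first rests on the rate gap between crotyl-type and hindered prenyl-type pinacol boronates, the second on high dilution and the six-membered closure.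

Step 11
Reactants: 19 6β-angeloyloxyelema-1,3,11(13)-triene-8α,9α-diol
Product: 20 6β-angeloyloxyelema-1,3,11(13)-triene-8α,9α,12,15-tetraol
Conditions: SeO2 (30 mol %), t-BuOOH (5 equiv), CH2Cl2, 0 → 23 °C
Reagents that add atoms: tert-butyl hydroperoxide, CC(C)(C)OO
Why: The catalytic Riley oxidation (ene reaction, then [2,3]-sigmatropic shift) should touch only the two electron-rich 1,1-disubstituted alkenes, at their methyl groups rather than the hindered ring methines, and any enal formed converges in step 12.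

Step 12
Reactants: 20 tetraol
Product: 21 6β-angeloyloxy-9α-hydroxy-15-oxoelema-1,3,11(13)-trien-12,8α-olide
Conditions: MnO2 (excess), CH2Cl2, 23 °C
Reagents that add atoms: none
Why: MnO2 oxidises only allylic alcohols: C15 stops at the enal, the C12 aldehyde is trapped by the equatorial C8 hydroxyl as a lactol and oxidised on to the trans-fused α-methylene lactone, and C9–OH is left untouched.

Step 13
Reactants: 21 hydroxy lactone enal
Product: 22 9α-acetoxy-6β-angeloyloxy-15-oxoelema-1,3,11(13)-trien-12,8α-olide (target)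
Conditions: Ac2O, DMAP, pyridine, 23 °C
Reagents that add atoms: acetic anhydride, CC(=O)OC(C)=O
Why: DMAP-catalysed acetylation caps the only remaining hydroxyl, and no stereocentre is affected.

Compound list
1 | 2,2-dimethoxyacetaldehyde | COC(OC)C=O | starting material
2 | ethyl 2-(triphenylphosphoranylidene)propanoate | CCOC(=O)C(C)=P(c1ccccc1)(c1ccccc1)c1ccccc1 | starting material
3 | ethyl (E)-4,4-dimethoxy-2-methylbut-2-enoate | CCOC(=O)/C(C)=C/C(OC)OC | intermediate
4 | ethyl (E)-2-methyl-4-oxobut-2-enoate | CCOC(=O)/C(C)=C/C=O | intermediate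
5 | 2,4-dimethylpenta-1,3-diene | CC(C)=CC(C)=C | starting material
6 | 2,4-dimethylpentadienylpotassium | [K+].[CH2-]C(C)=CC(C)=C | intermediate
7 | (2,4-dimethylpenta-2,4-dienyl)diisopinocampheylborane, Ipc from (+)-α-pinene | C=C(C)C=C(C)CB([C@@H]1C[C@@H]2C[C@H]([C@H]1C)C2(C)C)[C@@H]1C[C@@H]2C[C@H]([C@H]1C)C2(C)C | intermediate
8 | ethyl (2E,4R)-4-hydroxy-2,6-dimethyl-5-(prop-1-en-2-yl)hepta-2,6-dienoate | C=C(C)C(C(C)=C)[C@H](O)/C=C(C)/C(=O)OCC | intermediate
9 | acryloyl chloride | C=CC(=O)Cl | starting material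
10 | ethyl (2E,4R)-4-(acryloyloxy)-2,6-dimethyl-5-(prop-1-en-2-yl)hepta-2,6-dienoate | C=C(C)C(C(C)=C)[C@H](OC(=O)C=C)/C=C(C)/C(=O)OCC | intermediate
11 | ethyl (2E)-2-methyl-3-[(2R,3S)-4-methyl-6-oxo-3-(prop-1-en-2-yl)-3,6-dihydro-2H-pyran-2-yl]prop-2-enoate | O=C1C=C(C)[C@H](C(C)=C)[C@H](O1)/C=C(C)/C(=O)OCC | intermediate
12 | (2E,4R,5S,6Z)-2,6-dimethyl-5-(prop-1-en-2-yl)octa-2,6-diene-1,4,8-triol | OC/C=C(C)\[C@H](C(C)=C)[C@H](O)/C=C(C)/CO | intermediate
13 | dimethyl [(2E,4R,5S,6Z)-4-hydroxy-2,6-dimethyl-5-(prop-1-en-2-yl)octa-2,6-diene-1,8-diyl] biscarbonate | COC(=O)OC/C=C(C)\[C@H](C(C)=C)[C@H](O)/C=C(C)/COC(=O)OC | intermediate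
14 | (2E,4R,5S,6Z)-2,6-dimethyl-5-(prop-1-en-2-yl)-1,8-bis(pinacolboryl)octa-2,6-dien-4-ol | CC1(C)OB(C/C=C(C)\[C@H](C(C)=C)[C@H](O)/C=C(C)/CB2OC(C)(C)C(C)(C)O2)OC1(C)C | intermediate
15 | angelic anhydride, (Z)-2-methylbut-2-enoic anhydride | C/C=C(/C)C(=O)OC(=O)/C(C)=C\C | starting material
16 | (2E,4R,5S,6Z)-2,6-dimethyl-5-(prop-1-en-2-yl)-1,8-bis(pinacolboryl)octa-2,6-dien-4-yl (Z)-2-methylbut-2-enoate | CC1(C)OB(C/C=C(C)\[C@H](C(C)=C)[C@H](OC(=O)/C(C)=C\C)/C=C(C)/CB2OC(C)(C)C(C)(C)O2)OC1(C)C | intermediate
17 | glyoxal | O=CC=O | starting material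
18 | mono-adduct: C9 aldehyde with C8–OBpin, C7 isopropenyl, C6 O-angelate, C5 isopropenyl and the (Z)-C2 allylboronate | O=C[C@H](OB1OC(C)(C)C(C)(C)O1)[C@@H](C(C)=C)[C@@H](OC(=O)/C(C)=C\C)[C@@H](C(C)=C)/C(C)=C\CB1OC(C)(C)C(C)(C)O1 | intermediate
19 | 6β-angeloyloxyelema-1,3,11(13)-triene-8α,9α-diol | C=C[C@]1(C)[C@H](O)[C@H](O)[C@@H](C(C)=C)[C@@H](OC(=O)/C(C)=C\C)[C@H]1C(C)=C | intermediate
20 | 6β-angeloyloxyelema-1,3,11(13)-triene-8α,9α,12,15-tetraol | C=C[C@]1(C)[C@H](O)[C@H](O)[C@@H](C(=C)CO)[C@@H](OC(=O)/C(C)=C\C)[C@H]1C(=C)CO | intermediate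
21 | 6β-angeloyloxy-9α-hydroxy-15-oxoelema-1,3,11(13)-trien-12,8α-olide | C=C[C@]1(C)[C@H](O)[C@@H]2OC(=O)C(=C)[C@H]2[C@@H](OC(=O)/C(C)=C\C)[C@H]1C(=C)C=O | intermediate
22 | 9α-acetoxy-6β-angeloyloxy-15-oxoelema-1,3,11(13)-trien-12,8α-olide | C=C[C@]1(C)[C@H](OC(C)=O)[C@@H]2OC(=O)C(=C)[C@H]2[C@@H](OC(=O)/C(C)=C\C)[C@H]1C(=C)C=O | target

Total step count: 13. Longest linear sequence: 13 (steps 1 to 13).

Steps most likely to fail

Step 10.
- **Risk:** The order of events may be lost if the hindered C2 allylboronate adds to free dialdehyde before C7–C8 exists, with poor facial control. Monomeric glyoxal may polymerise, or one glyoxal may be bridged by two chains.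
- **Fallback:** It sets out from 16 and comes back at 19, and it uses a differentiated glyoxal equivalent.
- **Course:** 16 is treated with 1 (1.0 equiv, toluene, 23 °C). Only one formyl group is then on offer, and the E-allylboronate should give the acetal-masked mono-adduct F1. In the same flask LiBF4 in wet MeCN unmasks the C9 acetal. The aldehyde is caught at once by the Z-allylboronate through the same double chair, so both ring bonds are still made in one operation, and aqueous work-up gives 19.

Step 8.
- **Risk:** Syn–anti exchange of the π-allyl palladium may erode the Z geometry. The C6 hydroxyl may capture the π-allyl unit, or allyl–allyl coupling may occur.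
- **Fallback:** It sets out from 12 and comes back at 19, and it avoids π-allyl intermediates by changing the allyl metal to silicon.
- **Course:**
  - The primary hydroxyls are exchanged for chloride without allylic transposition (MsCl, LiCl, 2,4,6-collidine, DMF, 0 °C) to give the dichloro alcohol F2.
  - O6 is acylated with 15 (LiN(SiMe3)2, THF, −78 °C) to give the dichloro angelate F3.
  - HSiCl3, CuCl and i-Pr2NEt in Et2O replace each chloride at the primary carbon with retention of alkene geometry and give the bis(allyltrichlorosilane) F4, which is used crude.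
  - With 17 in DMF at 0 °C the hypervalent allylsilicates react through closed chairs with the same E-to-anti and Z-to-syn correlation. NaHCO3 work-up gives 19.

Step 11.
- **Risk:** Site selectivity may be poor (oxidation of the tertiary allylic C–H at C5 or C7), conversion of one of the two isopropenyl groups may be incomplete, or over-oxidation may occur.
- **Fallback:** It sets out from 19 and comes back at 20.
- **Course:**
  - Ene-type allylic chlorination with hypochlorous acid (NaOCl, CeCl3·7H2O, CH2Cl2/H2O, 0 °C) should convert both isopropenyl groups into the bis(allylic chloride) F5.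
  - Displacement with HCO2Na (Bu4NBr, DMF, 40 °C) gives the bis(formate) F6.
  - KHCO3 in MeOH cleaves only the formates and gives 20.

Further compounds
F1 | step 10 | C9 dimethyl acetal of 18 (C8–OBpin, (Z)-C2 allylboronate intact) | COC(OC)[C@H](OB1OC(C)(C)C(C)(C)O1)[C@@H](C(C)=C)[C@@H](OC(=O)/C(C)=C\C)[C@@H](C(C)=C)/C(C)=C\CB1OC(C)(C)C(C)(C)O1
F2 | step 8 | (2E,4R,5S,6Z)-1,8-dichloro-2,6-dimethyl-5-(prop-1-en-2-yl)octa-2,6-dien-4-ol | ClC/C=C(C)\[C@H](C(C)=C)[C@H](O)/C=C(C)/CCl
F3 | step 8 | (2E,4R,5S,6Z)-1,8-dichloro-2,6-dimethyl-5-(prop-1-en-2-yl)octa-2,6-dien-4-yl (Z)-2-methylbut-2-enoate | ClC/C=C(C)\[C@H](C(C)=C)[C@H](OC(=O)/C(C)=C\C)/C=C(C)/CCl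
F4 | step 8 | (2E,4R,5S,6Z)-2,6-dimethyl-5-(prop-1-en-2-yl)-1,8-bis(trichlorosilyl)octa-2,6-dien-4-yl (Z)-2-methylbut-2-enoate | Cl[Si](Cl)(Cl)C/C=C(C)\[C@H](C(C)=C)[C@H](OC(=O)/C(C)=C\C)/C=C(C)/C[Si](Cl)(Cl)Cl
F5 | step 11 | 6β-angeloyloxy-12,15-dichloroelema-1,3,11(13)-triene-8α,9α-diol | C=C[C@]1(C)[C@H](O)[C@H](O)[C@@H](C(=C)CCl)[C@@H](OC(=O)/C(C)=C\C)[C@H]1C(=C)CCl
F6 | step 11 | 6β-angeloyloxy-12,15-bis(formyloxy)elema-1,3,11(13)-triene-8α,9α-diol | C=C[C@]1(C)[C@H](O)[C@H](O)[C@@H](C(=C)COC=O)[C@@H](OC(=O)/C(C)=C\C)[C@H]1C(=C)COC=O
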